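**Retrosynthetic overview**
1. The target comes from an O5-silyl, 8-hydroxy macrocycle by O8-methacrylation and desilylation. The ten-membered carbocycle is closed last, at C7–C8, by an intramolecular Nozaki–Hiyama allylation of a 3-(bromomethyl)butenolide onto a C8 aldehyde; this also unveils the α-methylene lactone.
2. The butenolide (the lactone ring, made first from furan-3-ylmethanol) is joined at C5–C6 by an organocatalytic vinylogous aldol reaction with a bis-epoxy 2-substituted acrolein.
3. The 1,10-oxirane comes from a Shi epoxidation of a cis-vinyl epoxide. The 2,3-oxirane comes from a chiral phosphoric acid-catalysed (Z)-γ-chloroallylboration and ring closure on an achiral enal, which sets the first stereocentres.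
4. Achiral building blocks: 2-methylenepropane-1,3-diol (C3, C4, C5, C15); silylated but-3-yn-1-ol with AlMe3 and formaldehyde (C8, C9, C10, C1, C14, C2); furan-3-ylmethanol (C6, C7, C11–C13); methacrylic anhydride.
5. Ring order: butenolide → 2,3-oxirane → 1,10-oxirane → ten-membered carbocycle.

Assumption: positions are labelled C1–C15 as in a germacranolide (ring C1–C10, C14 = methyl on C10, C15 = methylene on C4, C11/C12/C13 = lactone α-carbon, carbonyl and exocyclic methylene), and these labels are kept for all intermediates. The target is then (1R,2S,3S,5R,6S,7R,8S,10R).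

**Fragment A (chloroallyl boronate)**

Step 1
Reactants: 1 2-methylenepropane-1,3-diol
Product: 2 2-[(triethylsilyloxy)methyl]prop-2-en-1-ol
Conditions: TESCl (0.33 equiv), Et3N, CH2Cl2, −78 → 0 °C (1 in excess, recovered)
Reagents that add atoms: chlorotriethylsilane (TESCl), CC[Si](Cl)(CC)CC
Why: Statistical mono-O-silylation of a symmetrical diol used in excess gives the mono-TES ether cleanly; no stereocentre is involved.

Step 2
Reactants: 2 2-[(triethylsilyloxy)methyl]prop-2-en-1-ol
Product: 3 {[2-(chloromethyl)prop-2-en-1-yl]oxy}triethylsilane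
Conditions: PPh3, NCS, CH2Cl2, −20 °C → rt
Reagents that add atoms: N-chlorosuccinimide, O=C1CCC(=O)N1Cl
Why: Appel-type chlorination converts the primary allylic alcohol into the chloride under neutral conditions that leave the TES ether untouched.

Step 3
Reactants: 3 {[2-(chloromethyl)prop-2-en-1-yl]oxy}triethylsilane
Product: 6 pinacol {(2E)-3-chloro-2-[(triethylsilyloxy)methyl]prop-2-en-1-yl}boronate (Cl cis to the CH2B arm), via α-chloroallyllithium 4 (not isolated), via lithium borate complex 5 (not isolated)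
Conditions: LDA (LiN(iPr)2), iPrOBpin, THF, −95 °C (in situ trapping); then TMSCl, −78 °C → rt
Reagents that add atoms: 2-isopropoxy-4,4,5,5-tetramethyl-1,3,2-dioxaborolane (iPrOBpin), CC(C)OB1OC(C)(C)C(C)(C)O1
Why: Deprotonation α to chlorine gives a chloride-chelated (endo) α-chloroallyllithium that is borylated in situ at the terminus remote from chlorine, which fixes Cl cis to the CH2B arm (the "Z-γ-chloroallyl" geometry) as in the classical γ-chloroallylborane preparation.

**Fragment B (butenolide donor)**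

Step 4
Reactants: 7 furan-3-ylmethanol
Product: 10 3-(hydroxymethyl)furan-2(5H)-one, via dilithiated furan 8 (not isolated), via furylboronate 9 (not isolated)
Conditions: n-BuLi (2.2 equiv), THF, −78 → 0 °C; B(OMe)3, −78 °C → rt; then 30% H2O2, AcOH, 0 °C → rt
Reagents that add atoms: hydrogen peroxide, OO
Why: Alkoxide-directed C2 lithiation, borylation and peroxide oxidation give the 2-hydroxyfuran, which tautomerises under the acidic work-up to the conjugated butenolide.

Step 5
Reactants: 10 3-(hydroxymethyl)furan-2(5H)-one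
Product: 11 3-[(tert-butyldimethylsilyloxy)methyl]furan-2(5H)-one
Conditions: TBSCl, imidazole, CH2Cl2, 0 °C → rt
Reagents that add atoms: tert-butyldimethylsilyl chloride (TBSCl), CC(C)(C)[Si](C)(C)Cl
Why: Standard silylation masks the C13 hydroxyl as a poor leaving group, so the later dienolate cannot eliminate it.

**Main line**

Step 6
Reactants: 12 tert-butyl(but-3-yn-1-yloxy)dimethylsilane
Product: 14 (E)-5-(tert-butyldimethylsilyloxy)-3-methylpent-2-en-1-ol, via alkenylalane 13 (not isolated)
Conditions: AlMe3, Cp2ZrCl2 (25 mol%), CH2Cl2, 0 °C → rt; then (CH2O)n, THF, 0 °C → rt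
Reagents that add atoms: trimethylaluminium, C[Al](C)C; paraformaldehyde (as formaldehyde), C=O
Why: Negishi zirconium-catalysed carboalumination adds Me–Al syn across the alkyne with methyl on the internal carbon, and hydroxymethylation of the alkenylalane with retention gives only the E trisubstituted alkene (C10=C1).

Step 7
Reactants: 14 (E)-5-(tert-butyldimethylsilyloxy)-3-methylpent-2-en-1-ol
Product: 15 (E)-5-(tert-butyldimethylsilyloxy)-3-methylpent-2-enal
Conditions: MnO2, CH2Cl2, rt
Reagents that add atoms: none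
Why: MnO2 oxidises the allylic alcohol chemoselectively to the enal without E/Z isomerisation.

Step 8
Reactants: 15 (E)-5-(tert-butyldimethylsilyloxy)-3-methylpent-2-enal; 6 pinacol {(2E)-3-chloro-2-[(triethylsilyloxy)methyl]prop-2-en-1-yl}boronate
Product: 18 (2R,3S)-2-[(1E)-4-(tert-butyldimethylsilyloxy)-2-methylbut-1-en-1-yl]-3-[3-(triethylsilyloxy)prop-1-en-2-yl]oxirane (cis), via borate ester 16 (not isolated), via syn-chlorohydrin 17 (not isolated)
Conditions: (S)-TRIP [(S)-3,3'-bis(2,4,6-triisopropylphenyl)-1,1'-binaphthyl-2,2'-diyl hydrogen phosphate, 5 mol%], 4 Å MS, toluene, −30 °C; then 2 M aq. NaOH, THF, 0 °C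
Reagents that add atoms: none
Why: Proposed new method: a chiral phosphoric acid-catalysed (Z)-γ-chloroallylboration with a 2-substituted γ-chloroallyl pinacol boronate (closest known chemistry: phosphoric acid-catalysed allyl- and crotylboration of aldehydes with pinacol boronates, and the stoichiometric diisopinocampheylborane chloroallylation), in which the acid hydrogen-bonds to the pseudo-axial boronate oxygen and its phosphoryl oxygen holds the formyl C–H in a closed chair, (S)-TRIP exposes the Si face of C2 and the chlorine (cis to the CH2B arm) sits axial to give the syn (2R,3R) chlorohydrin, which hydroxide closes by SN2 with inversion at C3 to the cis (2R,3S) epoxide.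

Step 9
Reactants: 18 cis-vinyl epoxide
Product: 19 (2R,2'S,3R,3'S)-3-[2-(tert-butyldimethylsilyloxy)ethyl]-3-methyl-3'-[3-(triethylsilyloxy)prop-1-en-2-yl]-2,2'-bioxirane (1R,2S,3S,10R in skeleton labels)
Conditions: D-fructose-derived Shi ketone (30 mol%), Oxone (2KHSO5·KHSO4·K2SO4), K2CO3, Bu4NHSO4, MeCN–DMM–aq. buffer (pH 10.5), 0 °C
Reagents that add atoms: potassium peroxymonosulfate (KHSO5, active part of Oxone), OOS(=O)(=O)[O-].[K+]
Why: Shi epoxidation, in which the chiral dioxirane attacks the E-trisubstituted C1=C10 alkene (the 1,1-disubstituted C4=C15 alkene is a poor substrate) through the spiro transition state, gives the trans (1R,10R) epoxide under catalyst control.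

Step 10
Reactants: 19 bis-epoxide TES ether
Product: 21 2-{(2S,3S)-3-[(2R,3R)-3-[2-(tert-butyldimethylsilyloxy)ethyl]-3-methyloxiran-2-yl]oxiran-2-yl}prop-2-enal, via alkoxysulfonium salt 20 (not isolated)
Conditions: (COCl)2, DMSO, CH2Cl2, −78 → −40 °C; then Et3N, −78 → 0 °C
Reagents that add atoms: none
Why: Direct Swern oxidation of a primary allylic TES ether (the primary TBS ether is inert) gives the C5 aldehyde in one operation without touching the epoxides.

Step 11
Reactants: 21 bis-epoxy enal; 11 3-[(tert-butyldimethylsilyloxy)methyl]furan-2(5H)-one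
Product: 23 (5S)-3-[(tert-butyldimethylsilyloxy)methyl]-5-[(1R)-1-(tert-butyldimethylsilyloxy)-2-{(2S,3S)-3-[(2R,3R)-3-[2-(tert-butyldimethylsilyloxy)ethyl]-3-methyloxiran-2-yl]oxiran-2-yl}prop-2-en-1-yl]furan-2(5H)-one, via aldol adduct 22 (not isolated)
Conditions: quinidine-derived tertiary-amine squaramide (10 mol%), CH2Cl2, −20 °C; then 2,6-lutidine, TBSOTf, −78 °C
Reagents that add atoms: tert-butyldimethylsilyl triflate (TBSOTf), CC(C)(C)[Si](C)(C)OS(=O)(=O)C(F)(F)F
Why: Direct vinylogous aldol reaction, in which the amine generates the furanolate of 11 while the squaramide hydrogen-bonds the aldehyde so that the γ-carbon (C6) adds 1,2 to the Si face of C5 to give the anti (5R,6S) adduct, and silylation in the same flask blocks retro-aldol and protects O5.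

Step 12
Reactants: 23 tris-TBS butenolide
Product: 24 (5S)-5-[(1R)-1-(tert-butyldimethylsilyloxy)-2-{(2S,3S)-3-[(2R,3R)-3-(2-hydroxyethyl)-3-methyloxiran-2-yl]oxiran-2-yl}prop-2-en-1-yl]-3-(hydroxymethyl)furan-2(5H)-one
Conditions: HF·pyridine, pyridine, THF, 0 °C
Reagents that add atoms: none
Why: Buffered HF·pyridine cleaves the two primary TBS ethers (O8, O13) much faster than the hindered secondary allylic one at O5.

Step 13
Reactants: 24 diol
Product: 25 (5S)-3-(bromomethyl)-5-[(1R)-1-(tert-butyldimethylsilyloxy)-2-{(2S,3S)-3-[(2R,3R)-3-(2-hydroxyethyl)-3-methyloxiran-2-yl]oxiran-2-yl}prop-2-en-1-yl]furan-2(5H)-one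
Conditions: NBS, Me2S, CH2Cl2, −20 → 0 °C; aqueous work-up
Reagents that add atoms: N-bromosuccinimide, O=C1CCC(=O)N1Br
Why: Corey–Kim halogenation is selective for allylic alcohols, because only the allylic alkoxysulfonium ion is displaced by bromide while the saturated C8 alcohol is returned on work-up.

Step 14
Reactants: 25 bromo alcohol
Product: 26 2-[(2R,3R)-3-{(2S,3S)-3-[(3R)-3-(tert-butyldimethylsilyloxy)-3-[(2S)-4-(bromomethyl)-5-oxo-2,5-dihydrofuran-2-yl]prop-1-en-2-yl]oxiran-2-yl}-2-methyloxiran-2-yl]acetaldehyde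
Conditions: Dess–Martin periodinane, NaHCO3, CH2Cl2, 0 °C
Reagents that add atoms: none
Why: Buffered Dess–Martin oxidation gives the base-sensitive β,γ-epoxy aldehyde under neutral conditions that tolerate the allylic bromide.

Step 15
Reactants: 26 bromo aldehyde
Product: 28 (1R,2S,3S,5R,6S,7R,8S,10R)-5-(tert-butyldimethylsilyloxy)-1,10:2,3-diepoxy-8-hydroxygermacra-4(15),11(13)-dien-12,6-olide, via allylchromium species 27 (not isolated)
Conditions: CrCl2 (8 equiv), THF, rt, slow addition of 26 (2 mM); aq. NH4Cl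
Reagents that add atoms: none
Why: Intramolecular Nozaki–Hiyama allylation, in which the allylchromium adds through its γ-carbon C7 to the C8 aldehyde in a chair transition state on the butenolide face opposite the C6 side chain, gives the trans 6,7-lactone (7R) and, from the ring-fixed E-type allyl geometry with an equatorial aldehyde substituent, the (8S) carbinol, while the double bond moves to the exocyclic position.

Step 16
Reactants: 28 macrocyclic 8-alcohol
Product: 29 (1R,2S,3S,5R,6S,7R,8S,10R)-5-(tert-butyldimethylsilyloxy)-1,10:2,3-diepoxy-8-(methacryloyloxy)germacra-4(15),11(13)-dien-12,6-olide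
Conditions: methacrylic anhydride, Et3N, DMAP (cat.), CH2Cl2, 0 °C → rt
Reagents that add atoms: methacrylic anhydride, C=C(C)C(=O)OC(=O)C(C)=C
Why: DMAP-catalysed acylation esterifies the only free hydroxyl (O8) with retention of configuration.

Step 17
Reactants: 29 silyl-protected methacrylate
Product: 30 ACon1_002091, (1R,2S,3S,5R,6S,7R,8S,10R)-1,10:2,3-diepoxy-5-hydroxy-8-(methacryloyloxy)germacra-4(15),11(13)-dien-12,6-olide
Conditions: HF·pyridine, THF, 0 °C → rt
Reagents that add atoms: none
Why: Fluoride-mediated desilylation under buffered, non-basic conditions frees O5 without acyl migration, conjugate addition or epoxide opening.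

**Compound list**
1 | 2-methylenepropane-1,3-diol | C=C(CO)CO | starting material
2 | 2-[(triethylsilyloxy)methyl]prop-2-en-1-ol | C=C(CO)CO[Si](CC)(CC)CC | intermediate
3 | {[2-(chloromethyl)prop-2-en-1-yl]oxy}triethylsilane | C=C(CCl)CO[Si](CC)(CC)CC | intermediate
4 | 1-chloro-2-[(triethylsilyloxy)methyl]allyllithium | [Li]C(Cl)C(=C)CO[Si](CC)(CC)CC | intermediate (not isolated)
5 | lithium isopropoxy(pinacolato){(2E)-3-chloro-2-[(triethylsilyloxy)methyl]prop-2-en-1-yl}borate | Cl/C=C(\C[B-]1(OC(C)C)OC(C)(C)C(C)(C)O1)CO[Si](CC)(CC)CC.[Li+] | intermediate (not isolated)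
6 | pinacol {(2E)-3-chloro-2-[(triethylsilyloxy)methyl]prop-2-en-1-yl}boronate (Cl cis to CH2B) | Cl/C=C(\CB1OC(C)(C)C(C)(C)O1)CO[Si](CC)(CC)CC | intermediate
7 | furan-3-ylmethanol | OCc1ccoc1 | starting material
8 | 2-lithio-3-(lithiooxymethyl)furan | [Li]OCc1ccoc1[Li] | intermediate (not isolated)
9 | dimethyl [3-(lithiooxymethyl)furan-2-yl]boronate | COB(OC)c1occc1CO[Li] | intermediate (not isolated)
10 | 3-(hydroxymethyl)furan-2(5H)-one | O=C1OCC=C1CO | intermediate
11 | 3-[(tert-butyldimethylsilyloxy)methyl]furan-2(5H)-one | O=C1OCC=C1CO[Si](C)(C)C(C)(C)C | intermediate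
12 | tert-butyl(but-3-yn-1-yloxy)dimethylsilane | C#CCCO[Si](C)(C)C(C)(C)C | starting material
13 | (E)-[4-(tert-butyldimethylsilyloxy)-2-methylbut-1-en-1-yl]dimethylalane | C[Al](C)/C=C(\C)CCO[Si](C)(C)C(C)(C)C | intermediate (not isolated)
14 | (E)-5-(tert-butyldimethylsilyloxy)-3-methylpent-2-en-1-ol | OC/C=C(\C)CCO[Si](C)(C)C(C)(C)C | intermediate
15 | (E)-5-(tert-butyldimethylsilyloxy)-3-methylpent-2-enal | O=C/C=C(\C)CCO[Si](C)(C)C(C)(C)C | intermediate
16 | pinacol borate ester of 17 (O2–Bpin) | CC(C)(C)[Si](C)(C)OCC/C(C)=C/[C@@H](OB1OC(C)(C)C(C)(C)O1)[C@H](Cl)C(=C)CO[Si](CC)(CC)CC | intermediate (not isolated)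
17 | (3R,4R,5E)-8-(tert-butyldimethylsilyloxy)-3-chloro-6-methyl-2-[(triethylsilyloxy)methyl]octa-1,5-dien-4-ol (syn-chlorohydrin) | CC(C)(C)[Si](C)(C)OCC/C(C)=C/[C@@H](O)[C@H](Cl)C(=C)CO[Si](CC)(CC)CC | intermediate (not isolated)
18 | (2R,3S)-2-[(1E)-4-(tert-butyldimethylsilyloxy)-2-methylbut-1-en-1-yl]-3-[3-(triethylsilyloxy)prop-1-en-2-yl]oxirane | CC(C)(C)[Si](C)(C)OCC/C(C)=C/[C@H]1O[C@H]1C(=C)CO[Si](CC)(CC)CC | intermediate
19 | (2R,2'S,3R,3'S)-3-[2-(tert-butyldimethylsilyloxy)ethyl]-3-methyl-3'-[3-(triethylsilyloxy)prop-1-en-2-yl]-2,2'-bioxirane | CC(C)(C)[Si](C)(C)OCC[C@@]1(C)O[C@@H]1[C@H]1O[C@H]1C(=C)CO[Si](CC)(CC)CC | intermediate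
20 | dimethyl(alkoxy)sulfonium chloride of the C5 alcohol derived from 19 | CC(C)(C)[Si](C)(C)OCC[C@@]1(C)O[C@@H]1[C@H]1O[C@H]1C(=C)CO[S+](C)C.[Cl-] | intermediate (not isolated)
21 | 2-{(2S,3S)-3-[(2R,3R)-3-[2-(tert-butyldimethylsilyloxy)ethyl]-3-methyloxiran-2-yl]oxiran-2-yl}prop-2-enal | CC(C)(C)[Si](C)(C)OCC[C@@]1(C)O[C@@H]1[C@H]1O[C@H]1C(=C)C=O | intermediate
22 | (5S)-3-[(tert-butyldimethylsilyloxy)methyl]-5-[(1R)-1-hydroxy-2-{bis-epoxide of 21}prop-2-en-1-yl]furan-2(5H)-one (anti aldol, 5R,6S) | CC(C)(C)[Si](C)(C)OCC[C@@]1(C)O[C@@H]1[C@H]1O[C@H]1C(=C)[C@@H](O)[C@H]1OC(=O)C(CO[Si](C)(C)C(C)(C)C)=C1 | intermediate (not isolated)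
23 | O5-TBS ether of 22 (tris-TBS butenolide) | CC(C)(C)[Si](C)(C)OCC[C@@]1(C)O[C@@H]1[C@H]1O[C@H]1C(=C)[C@@H](O[Si](C)(C)C(C)(C)C)[C@H]1OC(=O)C(CO[Si](C)(C)C(C)(C)C)=C1 | intermediate
24 | 8,13-diol with O5-TBS | OCC[C@@]1(C)O[C@@H]1[C@H]1O[C@H]1C(=C)[C@@H](O[Si](C)(C)C(C)(C)C)[C@H]1OC(=O)C(CO)=C1 | intermediate
25 | 13-bromo 8-alcohol with O5-TBS | OCC[C@@]1(C)O[C@@H]1[C@H]1O[C@H]1C(=C)[C@@H](O[Si](C)(C)C(C)(C)C)[C@H]1OC(=O)C(CBr)=C1 | intermediate
26 | 13-bromo C8 aldehyde with O5-TBS | O=CC[C@@]1(C)O[C@@H]1[C@H]1O[C@H]1C(=C)[C@@H](O[Si](C)(C)C(C)(C)C)[C@H]1OC(=O)C(CBr)=C1 | intermediate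
27 | C13 allylchromium dichloride derived from 26 | O=CC[C@@]1(C)O[C@@H]1[C@H]1O[C@H]1C(=C)[C@@H](O[Si](C)(C)C(C)(C)C)[C@H]1OC(=O)C(C[Cr](Cl)Cl)=C1 | intermediate (not isolated)
28 | (1R,2S,3S,5R,6S,7R,8S,10R)-5-(tert-butyldimethylsilyloxy)-1,10:2,3-diepoxy-8-hydroxygermacra-4(15),11(13)-dien-12,6-olide | O[C@H]1C[C@@]2(C)O[C@@H]2[C@H]2O[C@H]2C(=C)[C@@H](O[Si](C)(C)C(C)(C)C)[C@H]2OC(=O)C(=C)[C@@H]21 | intermediate
29 | 8-O-methacrylate of 28 | C=C(C)C(=O)O[C@H]1C[C@@]2(C)O[C@@H]2[C@H]2O[C@H]2C(=C)[C@@H](O[Si](C)(C)C(C)(C)C)[C@H]2OC(=O)C(=C)[C@@H]21 | intermediate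
30 | ACon1_002091 | C=C(C)C(=O)O[C@H]1C[C@@]2(C)O[C@@H]2[C@H]2O[C@H]2C(=C)[C@@H](O)[C@H]2OC(=O)C(=C)[C@@H]21 | target

**Step count and risks**

Total: 17 steps. Longest linear sequence: 13 steps (steps 1–3, then 8–17); 12 steps from alkyne 12.

Step 8 is the proposed new step and the most likely to fail. The risks are a slow reaction of the chlorine-deactivated boronate, α- versus γ-borylation in step 3 feeding it, and an untested level of enantiocontrol. The fallback sets out from 3 and 15 and comes back at 17 using known stoichiometric reagent control. Chloride 3 is lithiated with LiNCy2 at −95 °C in the presence of (−)-B-methoxydiisopinocampheylborane (from (+)-α-pinene) and treated with BF3·OEt2 to give [(2E)-3-chloro-2-(triethylsilyloxymethyl)allyl]diisopinocampheylborane F1. This adds to the Si face of 15 through the same chair to give the diisopinocampheylborinate of the syn-chlorohydrin F2. Ethanolamine work-up frees 17, and the NaOH closure of step 8 then gives 18.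

Step 11 may fail by conjugate addition to the 2-substituted acrolein, by retro-aldol, or by poor anti selectivity with this new aldehyde class.

Step 15 may fail by oligomerisation or by the wrong C8 configuration if the macrocycle forces the aldehyde substituent axial. The fallback sets out from 26 and comes back at 29 by stereochemical correction. If the ring closes to the (8R)-epimer of 28, (1R,2S,3S,5R,6S,7R,8R,10R)-5-(tert-butyldimethylsilyloxy)-1,10:2,3-diepoxy-8-hydroxygermacra-4(15),11(13)-dien-12,6-olide F3, this is esterified under Mitsunobu conditions (methacrylic acid, PPh3, DIAD, THF, 0 °C). The inversion at C8 gives 29 directly and replaces step 16.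

Further compounds
F1 | step 8 | [(2E)-3-chloro-2-(triethylsilyloxymethyl)allyl]diisopinocampheylborane (Ipc from (+)-α-pinene; Cl cis to CH2B) | Cl/C=C(\CB([C@@H]1C[C@@H]2C[C@@H](C2(C)C)[C@H]1C)[C@@H]1C[C@@H]2C[C@@H](C2(C)C)[C@H]1C)CO[Si](CC)(CC)CC
F2 | step 8 | diisopinocampheylborinate of syn-chlorohydrin 17 | CC(C)(C)[Si](C)(C)OCC/C(C)=C/[C@@H](OB([C@@H]1C[C@@H]2C[C@@H](C2(C)C)[C@H]1C)[C@@H]1C[C@@H]2C[C@@H](C2(C)C)[C@H]1C)[C@H](Cl)C(=C)CO[Si](CC)(CC)CC
F3 | step 15 | (8R)-epimer of 28 | O[C@@H]1C[C@@]2(C)O[C@@H]2[C@H]2O[C@H]2C(=C)[C@@H](O[Si](C)(C)C(C)(C)C)[C@H]2OC(=O)C(=C)[C@@H]21
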